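Remark on the chemistry: 4,4-dibromo-2,6-di-tert-butylcyclohexa-2,5-dien-1-one and the camphorsulfonamide diol ligand of step 2 are treated as purchasable reagents. Atom labels C1–C11 are those of the spiro[5.5]undecane skeleton of the target and are kept for every intermediate.

## Analysis of the target

The target 24 is a spiro[5.5]undecane. Ring A (C1–C6) holds a methyl-bearing C1=C2 alkene, an allylic C3 carbinol, a secondary bromide at C4 and a gem-dimethyl C5. Ring B (C6–C11) holds a secondary chloride at C8 and a tertiary bromide with a methyl group at C9. The five stereocentres are 3S, 4R, 6R, 8S and 9S: C3–OH and C4–Br are cis, C8–Cl and C9–Br are trans, chlorine lies on the ring B face that carries C1 and bromine on the face that carries C5. The spiro carbon C6 is an all-carbon quaternary centre next to quaternary C5, and its configuration is defined only by remote differences between the two arms of each ring. Sensitive groups are the tertiary bromide (ionisation, elimination), the vicinal bromide/chloride pair (reductive elimination by metals), the bromohydrin (epoxide closure with base) and the allylic alcohol (acid). The hard points are the C5–C6 bond between two fully substituted carbons, the absolute configuration at C6, and a halogen pattern at C8/C9 that is the reverse of what BrCl addition to a trisubstituted alkene delivers. The strategy rests on one feature of ring A: the C1(CH3)=C2–C3(OH) unit is the double-bond isomer of a 1-methylidene-3-ol, the product of an ene reaction between an isopropenyl group on C6 and an aldehyde at C3.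

## Retrosynthetic reasoning

24 to 23. No skeletal bond is cut; the C1=C2 alkene is moved to the exocyclic position. This exposes the homoallylic alcohol pattern of an ene product. Forward, the isomerisation can only go into ring A towards C2, because C6 carries no hydrogen.

23 to 21. The C2–C3 bond is cut. This is the only ring A bond whose cleavage leaves an aldehyde and an unactivated alkene, two groups that survive next to a tertiary bromide. It also removes a ring and the C3 stereocentre in one move. Forward, the aldehyde of 21 must add to the CH2 end of the isopropenyl group with oxygen cis to the C4 bromide.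

21 to 20. The C4–Br bond is cut. The α-position of an aldehyde is the one place where a reagent-controlled bromination is established, so C4 is set by a catalyst and not by the distant ring B centres.

20 to 17 (through 19). The C3 oxygen is removed back to a terminal vinyl group. The vinyl group is inert to everything done on ring B and is the only monosubstituted alkene in 17, so it can be addressed in the presence of the hindered isopropenyl group.

17 to 16. The isopropenyl C=CH2 bond is traced to an acetyl group. A carbonyl group at this position tolerates the acidic bromide-forming step that an isopropenyl group would not, so the alkene is unmasked only after the halogens are in place.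

16 to 13 (through 15 and 14). C9–Br and C8–Cl are cut back to the C8=C9 alkene. Direct BrCl addition would put chlorine on C9, so the halogens are introduced one at a time: epoxide, chloride at the secondary carbon with inversion, then bromide at the tertiary carbon with retention. The quaternary C6 with its large equatorial C5 arm locks ring B, so every one of these steps can be run in the trans-diaxial mode.

13 to 11. The acetyl C–CH3 bond is cut to a carboxylic acid, the natural product of an ester enolate rearrangement. This methyl carbon ends as the C1 methyl of 24.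

11 to 8. The C6–C7 bond is cut and the C9–O bond re-formed: an Ireland–Claisen ring contraction of a δ-lactone. This is the decisive simplification for ring B. It forms ring B, puts the alkene at C8=C9, and turns the hard-to-make quaternary C6 into a tertiary carbinol stereocentre at C9, whose configuration is carried over by the cyclic transition state.

8 to 5 and 6. The C8–C9 bond (vinyl to carbonyl) and the lactone C–O bond are cut. The stereocentre of 8 is then the result of an enantioselective vinyl addition to a methyl ketone.

5 to 1 and 2. The C6–C11 bond is cut by a Michael disconnection. Ester 1 already contains C1, C6, C5 with both methyl groups, C4 and C3, so the C5–C6 bond between the two quaternary carbons is bought and never has to be made.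

## Alternatives that were turned down

Alternative 1: Both ring alkenes, C1=C2 and C8=C9, are cut at once, leading to the acyclic tetraene (6R)-6-[(2E)-but-2-en-1-yl]-5,5,9-trimethyl-6-(prop-1-en-2-yl)deca-1,9-dien-3-one A2. Forward, the second-generation Hoveyda–Grubbs catalyst, RuCl2(H2IMes)(=CH–C6H4-2-OiPr), would close both rings to (6S)-1,5,5,9-tetramethylspiro[5.5]undeca-1,8-dien-3-one A1.
- For it: one catalytic operation makes both rings. The enone of A1 deactivates the ring A alkene, so ring B could be halogenated without competition; on this point it is stronger than the chosen route, which has to order its steps to avoid two reactive alkenes. Bromination at C4 and reduction at C3 of an enone are standard.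
- Against it: the stereogenic C6 of A2 carries four alkenyl arms and sits next to quaternary C5, so the hardest problem of the target is moved to an acyclic precursor with no obvious control element. The isopropenyl group between two quaternary carbons is a poor metathesis partner. The vinyl ketone can also pair with the butenyl arm to give a seven-membered ring.
- In its place, the chosen route sets C6 by chirality transfer from a carbinol, makes ring B in the same event, and forms C3 at the right oxidation level with its configuration.

Alternative 2: The C1–C6 bond is cut and ring B traced to a phenol, 6-(4-hydroxyphenyl)-6-methylhept-2-yn-4-one A4. Forward, the phenolate (or the phenol with AgOTf) would attack the ynone β-carbon through its para carbon to give 1,5,5-trimethylspiro[5.5]undeca-1,7,10-triene-3,9-dione A3.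
- For it: it is the shortest way to the carbon skeleton, from aromatic materials, with the ring A enone, its methyl group and the gem-dimethyl group in place. In step count to the skeleton it is stronger than the chosen route.
- Against it: A3 is achiral, because the two halves of ring B are identical, so the configuration of C6 has to come from a desymmetrisation of the cross-conjugated dienone in the presence of a second enone. Ring B then needs a methyl group at C9, removal of one alkene, relocation of the other and loss of the carbonyl oxygen before any halogen can be introduced.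
- In its place, the chosen route delivers the C6 configuration and a ring B that carries exactly one alkene, at the position where the halogens go.

Alternative 3: The C5–C6 and C4–Br bonds are cut in one polyene cyclisation of (E)-γ-bisabolene A6. Forward, a vanadium bromoperoxidase with H2O2 and KBr would brominate the terminal alkene, the exocyclic alkene would attack the tertiary carbon, and proton loss would give (4S,6R)-4-bromo-1,5,5,9-tetramethylspiro[5.5]undeca-1,8-diene A5.
- For it: it is biomimetic and makes ring A, the C4 bromide and the C5–C6 bond in one step from a C15 hydrocarbon. In brevity and in forming the quaternary pair it is stronger than anything in the chosen route.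
- Against it: the enzyme is not a shelf reagent, and control of the absolute configuration at C4 and C6 for this substrate would have to be found. A6 offers three alkenes to the brominating species. After A5, the C3 hydroxyl must be introduced by allylic oxidation cis to bromine, and ring B must be bromochlorinated next to an equally reactive C1=C2 alkene, with the regiochemistry problem unsolved.
- In its place, the chosen route assigns a control element to each stereocentre and introduces each functional group at a stage where only one alkene of its kind is present.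

Key step: step 12

## Steps

Step 1
Reactants: 1 methyl 3,3-dimethylpent-4-enoate; 2 but-3-en-2-one (methyl vinyl ketone)
Product: 5 methyl 2-(2-methylbut-3-en-2-yl)-5-oxohexanoate (racemic), via silyl ketene acetal 3 (not isolated), via silyl enol ether 4 (not isolated)
Conditions: LiN(iPr)2, THF, −78 °C; TMSCl; then 2, Tf2NH (2 mol %), CH2Cl2, −78 °C; 1 M HCl
Reagents that add atoms: none
Why: Mukaiyama–Michael addition: the silyl ketene acetal of 1 adds through its α-carbon to the unhindered β-carbon of 2 (C6–C11 bond), which avoids the 1,2-addition and polymerisation seen with lithium ester enolates and enones. The α-stereocentre is racemic and is erased in step 3.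

Step 2
Reactants: 5 methyl 2-(2-methylbut-3-en-2-yl)-5-oxohexanoate; 6 vinylmagnesium bromide
Product: 8 (6R)-6-ethenyl-6-methyl-3-(2-methylbut-3-en-2-yl)oxan-2-one (both C3 epimers), via hydroxy ester 7 (not isolated)
Conditions: 6, ZnCl2, 1,4-dioxane (gives divinylzinc, magnesium salts filtered off); Ti(OiPr)4 (1.2 equiv), trans-1,2-bis(hydroxycamphorsulfonamido)cyclohexane (10 mol %, antipode chosen for Si-face delivery), PhMe, 22 °C; then 60 °C; aq. NH4Cl
Reagents that add atoms: none
Why: Titanium/bis(sulfonamide) diol-catalysed enantioselective addition of a vinylzinc reagent to a ketone; the catalyst directs vinyl to the Si face of the methyl ketone and sets the 5R carbinol of 7. The tertiary titanium alkoxide then closes the δ-lactone by titanate transesterification with loss of methanol.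

Step 3
Reactants: 8 (6R)-6-ethenyl-6-methyl-3-(2-methylbut-3-en-2-yl)oxan-2-one
Product: 11 (1S)-4-methyl-1-(2-methylbut-3-en-2-yl)cyclohex-3-ene-1-carboxylic acid, via lactone silyl ketene acetal 9 (not isolated), via trimethylsilyl ester 10 (not isolated)
Conditions: LiN(iPr)2, TMSCl, THF, −78 → 22 °C; PhMe, 100 °C; 1 M HCl
Reagents that add atoms: none
Why: Ireland–Claisen rearrangement of a lactone silyl ketene acetal (ring contraction): the vinyl group can reach the ketene acetal carbon only across the ring face it occupies, through a boat transition state, so the 6R carbinol configuration is transferred to the quaternary carbon (C6, S in 11). The same [3,3] shift forms the C6–C7 bond, ring B and the C8=C9 alkene. Both C3 epimers of 8 give the same ketene acetal.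

Step 4
Reactants: 11 (1S)-4-methyl-1-(2-methylbut-3-en-2-yl)cyclohex-3-ene-1-carboxylic acid
Product: 13 1-[(1S)-4-methyl-1-(2-methylbut-3-en-2-yl)cyclohex-3-en-1-yl]ethan-1-one, via dilithium diolate 12 (not isolated)
Conditions: MeLi (3 equiv), Et2O, 0 → 35 °C; inverse quench into 1 M HCl, 0 °C
Reagents that add atoms: methyllithium, [Li]C
Why: Methyl ketone synthesis from a carboxylic acid: MeLi adds to the lithium carboxylate and the dilithium diolate does not collapse until hydrolysis, so no tertiary alcohol forms. The two alkenes are inert.

Step 5
Reactants: 13 1-[(1S)-4-methyl-1-(2-methylbut-3-en-2-yl)cyclohex-3-en-1-yl]ethan-1-one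
Product: 14 1-[(1S,4S,6R)-1-methyl-4-(2-methylbut-3-en-2-yl)-7-oxabicyclo[4.1.0]heptan-4-yl]ethan-1-one (epoxide oxygen anti to the acetyl group)
Conditions: mCPBA (1.05 equiv), NaHCO3, CH2Cl2, 0 °C
Reagents that add atoms: 3-chloroperoxybenzoic acid, O=C(OO)c1cccc(Cl)c1
Why: Prilezhaev epoxidation of the electron-rich trisubstituted alkene; the monosubstituted vinyl group is much slower. The tertiary alkyl arm on C6 is equatorial, so the acetyl group is pseudoaxial at the homoallylic carbon and shields its own face; oxygen should enter from the opposite face.

Step 6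
Reactants: 14 1-[(1S,4S,6R)-1-methyl-4-(2-methylbut-3-en-2-yl)-7-oxabicyclo[4.1.0]heptan-4-yl]ethan-1-one
Product: 15 1-[(1S,3S,4S)-3-chloro-4-hydroxy-4-methyl-1-(2-methylbut-3-en-2-yl)cyclohexyl]ethan-1-one
Conditions: LiCl, AcOH, THF, 22 °C
Reagents that add atoms: lithium chloride, [Li+].[Cl-]
Why: Epoxide opening by halide under weakly acidic, nucleophilic conditions (SN2). Attack at the secondary carbon C8 is also the trans-diaxial (Fürst–Plattner) mode for this epoxide face in the locked ring, so both preferences agree. Inversion at C8 places chlorine on the acetyl face and leaves the C9 oxygen untouched.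

Step 7
Reactants: 15 1-[(1S,3S,4S)-3-chloro-4-hydroxy-4-methyl-1-(2-methylbut-3-en-2-yl)cyclohexyl]ethan-1-one
Product: 16 1-[(1S,3S,4S)-4-bromo-3-chloro-4-methyl-1-(2-methylbut-3-en-2-yl)cyclohexyl]ethan-1-one
Conditions: TMSBr (2.2 equiv), CH2Cl2, −20 → 0 °C
Reagents that add atoms: bromotrimethylsilane, C[Si](C)(C)Br
Why: Conversion of a tertiary alcohol into the tertiary bromide by TMSBr (SN1). The anti-periplanar axial C8–Cl bond assists ionisation at C9 through a bridged chloronium-like ion, so bromide should enter C9 anti to chlorine, with retention, to give the trans-diaxial pair. The ketone and the monosubstituted vinyl group tolerate the HBr formed at this temperature.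

Step 8
Reactants: 16 1-[(1S,3S,4S)-4-bromo-3-chloro-4-methyl-1-(2-methylbut-3-en-2-yl)cyclohexyl]ethan-1-one
Product: 17 (1S,2S,4R)-1-bromo-2-chloro-1-methyl-4-(2-methylbut-3-en-2-yl)-4-(prop-1-en-2-yl)cyclohexane
Conditions: Cp2TiMe2 (3 equiv), PhMe/THF, 65 °C, dark
Reagents that add atoms: dimethyltitanocene, [CH3-].[CH3-].[Ti+4].c1cc[cH-]c1.c1cc[cH-]c1
Why: Petasis methylenation: the titanium methylidene formed on heating converts hindered, enolisable ketones into 1,1-disubstituted alkenes under neutral, non-basic conditions, so the tertiary bromide is not exposed to an ylide base or a strong Lewis acid. The new CH2 carbon becomes C2.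

Step 9
Reactants: 17 (1S,2S,4R)-1-bromo-2-chloro-1-methyl-4-(2-methylbut-3-en-2-yl)-4-(prop-1-en-2-yl)cyclohexane
Product: 19 3-[(1R,3S,4S)-4-bromo-3-chloro-4-methyl-1-(prop-1-en-2-yl)cyclohexyl]-3-methylbutan-1-ol, via trialkylborane 18 (not isolated)
Conditions: BH3·THF, 2-methylbut-2-ene (gives (Sia)2BH), THF, 0 °C; then 17, 0 → 22 °C; NaBO3·4H2O, H2O, 22 °C
Reagents that add atoms: sodium perborate, [Na+].[O-]OB=O
Why: Hydroboration–oxidation with a bulky dialkylborane: boron adds to the terminal carbon of the monosubstituted vinyl group, while the isopropenyl group on quaternary C6 is too hindered to compete. Perborate oxidation is mild enough for the halides.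

Step 10
Reactants: 19 3-[(1R,3S,4S)-4-bromo-3-chloro-4-methyl-1-(prop-1-en-2-yl)cyclohexyl]-3-methylbutan-1-ol
Product: 20 3-[(1R,3S,4S)-4-bromo-3-chloro-4-methyl-1-(prop-1-en-2-yl)cyclohexyl]-3-methylbutanal
Conditions: Dess–Martin periodinane, NaHCO3, CH2Cl2, 0 → 22 °C
Reagents that add atoms: none
Why: Dess–Martin oxidation of a primary alcohol to the aldehyde under buffered, non-basic conditions that leave the halides and the alkene alone.

Step 11
Reactants: 20 3-[(1R,3S,4S)-4-bromo-3-chloro-4-methyl-1-(prop-1-en-2-yl)cyclohexyl]-3-methylbutanal
Product: 21 (2R)-2-bromo-3-[(1R,3S,4S)-4-bromo-3-chloro-4-methyl-1-(prop-1-en-2-yl)cyclohexyl]-3-methylbutanal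
Conditions: (R)-2-{bis[3,5-bis(trifluoromethyl)phenyl][(trimethylsilyl)oxy]methyl}pyrrolidine (20 mol %), 4,4-dibromo-2,6-di-tert-butylcyclohexa-2,5-dien-1-one, PhCO2H (20 mol %), CH2Cl2/pentane, −40 °C; cold filtration through silica, used at once
Reagents that add atoms: 4,4-dibromo-2,6-di-tert-butylcyclohexa-2,5-dien-1-one, CC(C)(C)C1=CC(Br)(Br)C=C(C(C)(C)C)C1=O
Why: Enamine-catalysed α-bromination of an aldehyde with a diarylprolinol silyl ether: the E-enamine is brominated on the face away from the diaryl(silyloxy)methyl group, which for the R catalyst gives the 2R aldehyde (C4 of the target). The bromine donor is too mild to touch the isopropenyl group. The quaternary β-carbon slows enolisation, so the product should keep its configuration until step 12.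

Step 12
Reactants: 21 (2R)-2-bromo-3-[(1R,3S,4S)-4-bromo-3-chloro-4-methyl-1-(prop-1-en-2-yl)cyclohexyl]-3-methylbutanal
Product: 23 (3S,4R,6R,8S,9S)-4,9-dibromo-8-chloro-5,5,9-trimethyl-1-methylidenespiro[5.5]undecan-3-ol, via aluminium alkoxide 22 (not isolated)
Conditions: Me2AlCl (1.5 equiv), CH2Cl2, −78 → −40 °C; aq. KNaC4H4O6
Reagents that add atoms: none
Why: Type 2 intramolecular carbonyl-ene reaction: Me2AlCl binds the aldehyde oxygen, the CH2 terminus of the isopropenyl group (C2) adds to the aldehyde carbon C3, and a hydrogen of the isopropenyl methyl passes to oxygen through a six-centre array, so that this methyl ends as the exocyclic C1 methylene. The closest known reaction type is the Me2AlCl-promoted cyclisation of aldehydes onto a tethered 1,1-disubstituted alkene to give 3-methylenecyclohexanols. Ring A closes as a six-membered ring by C2–C3 bond formation, exo with respect to the carbonyl group and with both ene carbons inside the new ring, through a chair in which the tether sits on the central ene carbon. The only new stereocentre, C3, is controlled by C4: the C4–Br bond lies equatorial and anti to the forming C2–C3 bond (the polar Felkin–Anh arrangement), while the carbonyl oxygen has to stand axial to reach the methyl hydrogen, which places OH cis to Br (3S). The step needs ring closure to outrun methyl transfer from aluminium and ionisation of the C9 bromide; the α-bromo aldehyde is a strongly activated enophile that should react at −78 °C, the C5 gem-dimethyl group and quaternary C6 hold ene and enophile together, and the C9 bromide is deactivated towards ionisation by the neighbouring chlorine. Me2AlCl removes the transferred proton as methane, giving alkoxide 22, so no protic acid is left to add to the new methylene group or to epimerise C4.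

Step 13
Reactants: 23 (3S,4R,6R,8S,9S)-4,9-dibromo-8-chloro-5,5,9-trimethyl-1-methylidenespiro[5.5]undecan-3-ol
Product: 24 (3S,4R,6R,8S,9S)-4,9-dibromo-8-chloro-1,5,5,9-tetramethylspiro[5.5]undec-1-en-3-ol
Conditions: chloro[N,N′-bis(3,5-di-tert-butylsalicylidene)cyclohexane-1,2-diaminato]cobalt (trivalent cobalt, 3 mol %), PhSiH3 (6 mol %), benzene, 22 °C
Reagents that add atoms: none
Why: Alkene isomerisation by hydrogen-atom transfer from a cobalt hydride: a hydrogen atom adds to the exocyclic CH2, and the tertiary C1 radical can give a new alkene only by losing hydrogen from C2, because C6 is quaternary. The trisubstituted endocyclic alkene is the thermodynamic product, and the neutral radical conditions should spare the halides and the new allylic alcohol.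

## Compound list

1 | methyl 3,3-dimethylpent-4-enoate | COC(=O)CC(C)(C)C=C | starting material
2 | but-3-en-2-one (methyl vinyl ketone) | CC(=O)C=C | starting material
3 | [(1-methoxy-3,3-dimethylpenta-1,4-dien-1-yl)oxy]trimethylsilane | COC(O[Si](C)(C)C)=CC(C)(C)C=C | intermediate
4 | methyl 2-(2-methylbut-3-en-2-yl)-5-[(trimethylsilyl)oxy]hex-4-enoate | COC(=O)C(CC=C(C)O[Si](C)(C)C)C(C)(C)C=C | intermediate
5 | methyl 2-(2-methylbut-3-en-2-yl)-5-oxohexanoate (racemic) | COC(=O)C(CCC(C)=O)C(C)(C)C=C | intermediate
6 | vinylmagnesium bromide | C=C[Mg]Br | starting material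
7 | methyl (5R)-5-hydroxy-5-methyl-2-(2-methylbut-3-en-2-yl)hept-6-enoate (both C2 epimers) | COC(=O)C(CC[C@@](C)(O)C=C)C(C)(C)C=C | intermediate
8 | (6R)-6-ethenyl-6-methyl-3-(2-methylbut-3-en-2-yl)oxan-2-one (both C3 epimers) | O=C1O[C@@](C)(C=C)CCC1C(C)(C)C=C | intermediate
9 | {[(2R)-2-ethenyl-2-methyl-5-(2-methylbut-3-en-2-yl)-3,4-dihydro-2H-pyran-6-yl]oxy}trimethylsilane | C=C[C@@]1(C)CCC(C(C)(C)C=C)=C(O[Si](C)(C)C)O1 | intermediate
10 | trimethylsilyl (1S)-4-methyl-1-(2-methylbut-3-en-2-yl)cyclohex-3-ene-1-carboxylate | C[Si](C)(C)OC(=O)[C@@]1(C(C)(C)C=C)CCC(C)=CC1 | intermediate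
11 | (1S)-4-methyl-1-(2-methylbut-3-en-2-yl)cyclohex-3-ene-1-carboxylic acid | OC(=O)[C@@]1(C(C)(C)C=C)CCC(C)=CC1 | intermediate
12 | dilithium 1-[(1S)-4-methyl-1-(2-methylbut-3-en-2-yl)cyclohex-3-en-1-yl]ethane-1,1-bis(olate) | [Li+].[Li+].CC([O-])([O-])[C@@]1(C(C)(C)C=C)CCC(C)=CC1 | intermediate
13 | 1-[(1S)-4-methyl-1-(2-methylbut-3-en-2-yl)cyclohex-3-en-1-yl]ethan-1-one | CC(=O)[C@@]1(C(C)(C)C=C)CCC(C)=CC1 | intermediate
14 | 1-[(1S,4S,6R)-1-methyl-4-(2-methylbut-3-en-2-yl)-7-oxabicyclo[4.1.0]heptan-4-yl]ethan-1-one | CC(=O)[C@@]1(C(C)(C)C=C)CC[C@]2(C)O[C@@H]2C1 | intermediate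
15 | 1-[(1S,3S,4S)-3-chloro-4-hydroxy-4-methyl-1-(2-methylbut-3-en-2-yl)cyclohexyl]ethan-1-one | CC(=O)[C@@]1(C(C)(C)C=C)CC[C@](C)(O)[C@@H](Cl)C1 | intermediate
16 | 1-[(1S,3S,4S)-4-bromo-3-chloro-4-methyl-1-(2-methylbut-3-en-2-yl)cyclohexyl]ethan-1-one | CC(=O)[C@@]1(C(C)(C)C=C)CC[C@](C)(Br)[C@@H](Cl)C1 | intermediate
17 | (1S,2S,4R)-1-bromo-2-chloro-1-methyl-4-(2-methylbut-3-en-2-yl)-4-(prop-1-en-2-yl)cyclohexane | C=C(C)[C@@]1(C(C)(C)C=C)CC[C@](C)(Br)[C@@H](Cl)C1 | intermediate
18 | {3-[(1R,3S,4S)-4-bromo-3-chloro-4-methyl-1-(prop-1-en-2-yl)cyclohexyl]-3-methylbutyl}bis(3-methylbutan-2-yl)borane | C=C(C)[C@@]1(C(C)(C)CCB(C(C)C(C)C)C(C)C(C)C)CC[C@](C)(Br)[C@@H](Cl)C1 | intermediate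
19 | 3-[(1R,3S,4S)-4-bromo-3-chloro-4-methyl-1-(prop-1-en-2-yl)cyclohexyl]-3-methylbutan-1-ol | C=C(C)[C@@]1(C(C)(C)CCO)CC[C@](C)(Br)[C@@H](Cl)C1 | intermediate
20 | 3-[(1R,3S,4S)-4-bromo-3-chloro-4-methyl-1-(prop-1-en-2-yl)cyclohexyl]-3-methylbutanal | C=C(C)[C@@]1(C(C)(C)CC=O)CC[C@](C)(Br)[C@@H](Cl)C1 | intermediate
21 | (2R)-2-bromo-3-[(1R,3S,4S)-4-bromo-3-chloro-4-methyl-1-(prop-1-en-2-yl)cyclohexyl]-3-methylbutanal | C=C(C)[C@@]1(C(C)(C)[C@@H](Br)C=O)CC[C@](C)(Br)[C@@H](Cl)C1 | intermediate
22 | chloro(methyl)aluminium (3S,4R,6R,8S,9S)-4,9-dibromo-8-chloro-5,5,9-trimethyl-1-methylidenespiro[5.5]undecan-3-olate | C=C1C[C@H](O[Al](C)Cl)[C@H](Br)C(C)(C)[C@@]12CC[C@](C)(Br)[C@@H](Cl)C2 | intermediate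
23 | (3S,4R,6R,8S,9S)-4,9-dibromo-8-chloro-5,5,9-trimethyl-1-methylidenespiro[5.5]undecan-3-ol | C=C1C[C@H](O)[C@H](Br)C(C)(C)[C@@]12CC[C@](C)(Br)[C@@H](Cl)C2 | intermediate
24 | (3S,4R,6R,8S,9S)-4,9-dibromo-8-chloro-1,5,5,9-tetramethylspiro[5.5]undec-1-en-3-ol | CC1=C[C@H](O)[C@H](Br)C(C)(C)[C@@]12CC[C@](C)(Br)[C@@H](Cl)C2 | target

## Step count and least certain steps

Total step count: 13. Longest linear sequence: 13 steps (1 to 24); the route is fully linear.

Step 12 (key step). The most likely failure is poor facial selectivity at the aldehyde: the oxygen-axial transition state suffers a syn-axial contact with one C5 methyl group, so the oxygen-equatorial pathway may compete. A second risk is Lewis-acid ionisation of the C9 bromide. The fallback sets out from 21 and comes back at 23. The cyclisation is run without regard to the C3 ratio, and the mixture of 23 and its epimer (3R,4R,6R,8S,9S)-4,9-dibromo-8-chloro-5,5,9-trimethyl-1-methylidenespiro[5.5]undecan-3-ol F1 is oxidised with Dess–Martin periodinane to (4R,6R,8S,9S)-4,9-dibromo-8-chloro-5,5,9-trimethyl-1-methylidenespiro[5.5]undecan-3-one F2. Reduction with iBu2AlH at −78 °C should then deliver hydride anti to the C4–Br bond and give the cis bromohydrin 23. C3 is then set by a reagent-controlled reduction and no longer by the ene transition state.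

Step 2. The most likely failure is low enantioselectivity, because the methyl group and the CH2CH2 chain of 5 differ little in size and residual magnesium salts promote the uncatalysed addition. The fallback sets out from 5 and comes back at 11. Vinylmagnesium bromide with CeCl3 adds to 5 without stereocontrol, and lactonisation gives racemic 6-ethenyl-6-methyl-3-(2-methylbut-3-en-2-yl)oxan-2-one F3. The conditions of step 3 convert it into racemic 4-methyl-1-(2-methylbut-3-en-2-yl)cyclohex-3-ene-1-carboxylic acid F4. F4 is resolved by crystallisation of its salt with 1-phenylethylamine (used as whichever enantiomer gives the less soluble salt of the S acid), 1-phenylethan-1-aminium (1S)-4-methyl-1-(2-methylbut-3-en-2-yl)cyclohex-3-ene-1-carboxylate F5, and acidification returns 11. The same salt formation can serve to upgrade material of incomplete enantiopurity from the catalytic route.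

Step 6. The most likely failure is participation of the axial acetyl oxygen at C8, or competing opening at the tertiary carbon C9.

Step 7. The most likely failure is loss of a proton from the C9 cation (elimination) or capture of bromide syn to chlorine if bridging by chlorine is weak. The fallback sets out from 13 and comes back at 16, and makes no new compound. Alkene 13 is treated with N-bromosuccinimide and Et4NCl in CH2Cl2 at −78 °C (a BrCl equivalent). It relies on the bromonium ion forming on the face away from the acetyl group and on trans-diaxial opening by chloride at C8 overriding the Markovnikov preference; the constitutional isomer with the halogens exchanged is the expected by-product.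

Step 8. The most likely failure is slow methylenation of the very congested carbonyl group, with thermal loss of HBr from the tertiary bromide during long heating. The fallback sets out from 16 and comes back at 17. MeCeCl2 (from MeLi and CeCl3, THF, −78 °C), which is weakly basic, adds to the ketone to give 2-[(1S,3S,4S)-4-bromo-3-chloro-4-methyl-1-(2-methylbut-3-en-2-yl)cyclohexyl]propan-2-ol F6. Dehydration with methyl N-(triethylammoniosulfonyl)carbamate (Burgess reagent) can then give only the isopropenyl group of 17, because the carbinol carbon has hydrogen only on its methyl groups.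

Step 11. The most likely failure is slow enamine formation at the neopentyl-type aldehyde, erosion of catalyst control by the nearby quaternary C6, or epimerisation of the α-bromo aldehyde during handling. The fallback sets out from 20 and comes back at 24.
- Me2AlCl cyclises 20 by the same ene reaction to (6S,8S,9S)-9-bromo-8-chloro-5,5,9-trimethyl-1-methylidenespiro[5.5]undecan-3-ol F7 (either C3 epimer).
- Dess–Martin oxidation, then Et3N to move the alkene into conjugation, gives (6S,8S,9S)-9-bromo-8-chloro-1,5,5,9-tetramethylspiro[5.5]undec-1-en-3-one F8.
- Kinetic deprotonation at C4 with LiN(SiMe3)2 at −78 °C and bromination with N-bromosuccinimide gives (4R,6R,8S,9S)-4,9-dibromo-8-chloro-1,5,5,9-tetramethylspiro[5.5]undec-1-en-3-one F9, the equatorial bromide being expected under substrate control.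
- 1,2-Reduction with iBu2AlH anti to bromine gives 24 directly.

## Further compounds

F1 | step 12 | (3R,4R,6R,8S,9S)-4,9-dibromo-8-chloro-5,5,9-trimethyl-1-methylidenespiro[5.5]undecan-3-ol | C=C1C[C@@H](O)[C@H](Br)C(C)(C)[C@@]12CC[C@](C)(Br)[C@@H](Cl)C2
F2 | step 12 | (4R,6R,8S,9S)-4,9-dibromo-8-chloro-5,5,9-trimethyl-1-methylidenespiro[5.5]undecan-3-one | C=C1CC(=O)[C@H](Br)C(C)(C)[C@@]12CC[C@](C)(Br)[C@@H](Cl)C2
F3 | step 2 | 6-ethenyl-6-methyl-3-(2-methylbut-3-en-2-yl)oxan-2-one (racemic, all stereoisomers) | O=C1OC(C)(C=C)CCC1C(C)(C)C=C
F4 | step 2 | 4-methyl-1-(2-methylbut-3-en-2-yl)cyclohex-3-ene-1-carboxylic acid (racemic) | OC(=O)C1(C(C)(C)C=C)CCC(C)=CC1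
F5 | step 2 | 1-phenylethan-1-aminium (1S)-4-methyl-1-(2-methylbut-3-en-2-yl)cyclohex-3-ene-1-carboxylate (one enantiomer of the cation, drawn without its configuration) | CC([NH3+])c1ccccc1.[O-]C(=O)[C@@]1(C(C)(C)C=C)CCC(C)=CC1
F0 | step 7 | none | none
F6 | step 8 | 2-[(1S,3S,4S)-4-bromo-3-chloro-4-methyl-1-(2-methylbut-3-en-2-yl)cyclohexyl]propan-2-ol | CC(C)(O)[C@@]1(C(C)(C)C=C)CC[C@](C)(Br)[C@@H](Cl)C1
F7 | step 11 | (6S,8S,9S)-9-bromo-8-chloro-5,5,9-trimethyl-1-methylidenespiro[5.5]undecan-3-ol (either C3 epimer) | C=C1CC(O)CC(C)(C)[C@@]12CC[C@](C)(Br)[C@@H](Cl)C2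
F8 | step 11 | (6S,8S,9S)-9-bromo-8-chloro-1,5,5,9-tetramethylspiro[5.5]undec-1-en-3-one | CC1=CC(=O)CC(C)(C)[C@@]12CC[C@](C)(Br)[C@@H](Cl)C2
F9 | step 11 | (4R,6R,8S,9S)-4,9-dibromo-8-chloro-1,5,5,9-tetramethylspiro[5.5]undec-1-en-3-one | CC1=CC(=O)[C@H](Br)C(C)(C)[C@@]12CC[C@](C)(Br)[C@@H](Cl)C2
A1 | alternative 1 | (6S)-1,5,5,9-tetramethylspiro[5.5]undeca-1,8-dien-3-one | CC1=CC(=O)CC(C)(C)[C@@]12CCC(C)=CC2
A2 | alternative 1 | (6R)-6-[(2E)-but-2-en-1-yl]-5,5,9-trimethyl-6-(prop-1-en-2-yl)deca-1,9-dien-3-one | C=CC(=O)CC(C)(C)[C@@](C(C)=C)(C/C=C/C)CCC(C)=C
A3 | alternative 2 | 1,5,5-trimethylspiro[5.5]undeca-1,7,10-triene-3,9-dione | CC1=CC(=O)CC(C)(C)C12C=CC(=O)C=C2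
A4 | alternative 2 | 6-(4-hydroxyphenyl)-6-methylhept-2-yn-4-one | CC#CC(=O)CC(C)(C)c1ccc(O)cc1
A5 | alternative 3 | (4S,6R)-4-bromo-1,5,5,9-tetramethylspiro[5.5]undeca-1,8-diene | CC1=CC[C@H](Br)C(C)(C)[C@@]12CCC(C)=CC2
A6 | alternative 3 | (E)-γ-bisabolene, (4E)-1-methyl-4-(6-methylhept-5-en-2-ylidene)cyclohex-1-ene | CC1=CC/C(CC1)=C(\C)CCC=C(C)C
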